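**Retrosynthetic overview** (labdane numbering: C15 = ester carbon, C17 = exocyclic CH2, C18 = CH2OAc carbon, C19/C20 = methyls on C4/C10)

1. Target 18 ⇐ bicycle 14 by removal of the C3 hydroxyl and exchange of O-silyl for O-acetyl at C18.
2. 14 ⇐ one cationic bicyclisation of the acyclic (3S,4S)-epoxy allylsilane 13: bond C4–C5 closes ring A (C1–C5, C10) first, bond C9–C10 closes ring B (C5–C10) second; quaternary C4 (C18 equatorial), C5, quaternary C10 and C9 are set as a group, and loss of silicon leaves the exocyclic C8=C17 alkene.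
3. 13 ⇐ Sharpless epoxidation of (E)-allylic alcohol 11; this oxirane is the only catalyst-set stereo element, and all ring centres are relayed from it.
4. 11 ⇐ Negishi coupling (C9–C11) of alkenyl iodide 6 with the zinc reagent from hemiester 7 (C13 bought); 6 ⇐ carbocupration (C8–C17) of enynol 4 ⇐ (E)-geranylacetone 1.

Key step: step 9

Assumption: the target is read as methyl (4R,5R,9S,10R,13R)-18-acetoxylabd-8(17)-en-15-oate (trans-decalin, equatorial 4α-CH2OAc, axial 4β- and 10β-methyls, equatorial C9 side chain); isomerically pure (E)-geranylacetone and methyl hydrogen (R)-3-methylglutarate are taken as commercial.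

**Route**

Step 1
Reactants: 1 (5E)-6,10-dimethylundeca-5,9-dien-2-one [(E)-geranylacetone]
Product: 3 (5E)-6,10-dimethylundeca-5,9-dien-1-yne, via enol phosphate 2 (not isolated)
Conditions: LDA (1.05 equiv), THF, −78 °C; ClP(O)(OEt)2, −78 °C → rt; LDA (2.3 equiv), −78 °C → rt; H2O
Reagents that add atoms: diethyl chlorophosphate, CCOP(=O)(Cl)OCC (gives the phosphate of intermediate 2 only; no reagent atom remains in 3)
Why: One-pot conversion of a methyl ketone into a terminal alkyne: kinetic deprotonation on the methyl side, O-phosphorylation to the terminal enol phosphate and base-induced β-elimination of diethyl phosphate, which leaves the (5E)-alkene untouched.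

Step 2
Reactants: 3 (5E)-6,10-dimethylundeca-5,9-dien-1-yne
Product: 4 (2E,6E)-2,6-dimethylundeca-2,6-dien-10-yn-1-ol
Conditions: SeO2 (0.5 equiv), salicylic acid (0.1 equiv), t-BuOOH (3 equiv), CH2Cl2, 0 °C → rt, stopped at partial conversion (3 recycled)
Reagents that add atoms: tert-butyl hydroperoxide, CC(C)(C)OO
Why: Catalytic SeO2/t-BuOOH allylic oxidation (ene reaction then [2,3]-sigmatropic shift) attacks the (E)-methyl of the terminal gem-dimethyl alkene, as is usual for geranyl- and farnesyl-type chains, and so should give the (E)-allylic alcohol whose oxygen becomes C18–O.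

Step 3
Reactants: 4 (2E,6E)-2,6-dimethylundeca-2,6-dien-10-yn-1-ol
Product: 6 (2E,6E,10Z)-11-iodo-2,6-dimethyl-10-[(trimethylsilyl)methyl]undeca-2,6,10-trien-1-ol, via alkenylcopper 5 (not isolated)
Conditions: Me3SiCH2MgCl (3.2 equiv; the first equivalent converts 4 into its ClMg alkoxide), CuBr·SMe2 (2.1 equiv), Et2O/Me2S, −40 → 0 °C, then rt, 16 h; I2 (2.5 equiv), THF, −40 → 0 °C; aq. NH4Cl/Na2S2O3
Reagents that add atoms: (trimethylsilyl)methylmagnesium chloride, C[Si](C)(C)C[Mg]Cl; iodine, II; copper(I) bromide–dimethyl sulfide, CSC.[Cu]Br (copper and magnesium stay in intermediate 5 only)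
Why: Carbocupration of a terminal alkyne with an α-silyl organocopper reagent is a syn addition that puts the silylmethyl group on the internal carbon (future C8) and copper on the terminal one (future C9), and iodinolysis with retention should fix the (10Z) geometry that places CH2SiMe3 cis to the later C11 substituent.

Step 4
Reactants: 7 (3R)-5-methoxy-3-methyl-5-oxopentanoic acid [methyl hydrogen (R)-3-methylglutarate]
Product: 8 methyl (3R)-5-hydroxy-3-methylpentanoate
Conditions: BH3·SMe2 (1.1 equiv), THF, 0 °C → rt; MeOH quench; used at once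
Reagents that add atoms: none
Why: Chemoselective borane reduction of a carboxylic acid beside a methyl ester; the bought stereocentre (future C13) is not touched.

Step 5
Reactants: 8 methyl (3R)-5-hydroxy-3-methylpentanoate
Product: 9 methyl (3S)-5-iodo-3-methylpentanoate
Conditions: I2, PPh3, imidazole, CH2Cl2, 0 °C
Reagents that add atoms: iodine, II
Why: Appel-type iodination of the primary alcohol under neutral conditions, run directly to forestall lactonisation of the δ-hydroxy ester (the descriptor changes to S only because of CIP priorities).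

Step 6
Reactants: 6 (2E,6E,10Z)-11-iodo-2,6-dimethyl-10-[(trimethylsilyl)methyl]undeca-2,6,10-trien-1-ol; 9 methyl (3S)-5-iodo-3-methylpentanoate
Product: 11 methyl (3R,6Z,10E,14E)-16-hydroxy-3,11,15-trimethyl-7-[(trimethylsilyl)methyl]hexadeca-6,10,14-trienoate, via alkylzinc iodide 10 (not isolated)
Conditions: 9 (2.5 equiv), Zn dust (activated), LiCl, THF, 40 °C; then 6, Pd(OAc)2 (3 mol%), SPhos (6 mol%), THF, rt
Reagents that add atoms: zinc, [Zn] (stays in intermediate 10 only)
Why: LiCl-promoted zinc insertion into the primary iodide followed by Negishi sp3–sp2 coupling, which keeps the alkenyl geometry and tolerates ester, free alcohol and allylsilane, so that C11 ends cis to CH2SiMe3 (C7 and C11 trans, as needed for an equatorial C9 side chain).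

Step 7
Reactants: 11 methyl (3R,6Z,10E,14E)-16-hydroxy-3,11,15-trimethyl-7-[(trimethylsilyl)methyl]hexadeca-6,10,14-trienoate
Product: 12 methyl (3R,6Z,10E)-13-[(2S,3S)-3-(hydroxymethyl)-3-methyloxiran-2-yl]-3,11-dimethyl-7-[(trimethylsilyl)methyl]trideca-6,10-dienoate
Conditions: Ti(OiPr)4 (0.1 equiv), L-(+)-diethyl tartrate (0.12 equiv), t-BuOOH (2 equiv, anhydrous), 4 Å MS, CH2Cl2, −20 °C
Reagents that add atoms: tert-butyl hydroperoxide, CC(C)(C)OO
Why: Sharpless asymmetric epoxidation, in which L-(+)-tartrate should deliver oxygen to the face that gives the (2S,3S)-epoxy alcohol (labdane 3S,4S, C2 and CH2OH trans on the oxirane), and only the allylic-alcohol alkene reacts while the isolated alkene and the allylsilane are inert to Ti/t-BuOOH.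

Step 8
Reactants: 12 methyl (3R,6Z,10E)-13-[(2S,3S)-3-(hydroxymethyl)-3-methyloxiran-2-yl]-3,11-dimethyl-7-[(trimethylsilyl)methyl]trideca-6,10-dienoate
Product: 13 methyl (3R,6Z,10E)-13-[(2S,3S)-3-({[tert-butyl(dimethyl)silyl]oxy}methyl)-3-methyloxiran-2-yl]-3,11-dimethyl-7-[(trimethylsilyl)methyl]trideca-6,10-dienoate
Conditions: TBSCl, imidazole, CH2Cl2, 0 °C → rt
Reagents that add atoms: tert-butyldimethylsilyl chloride, CC(C)(C)[Si](C)(C)Cl
Why: Standard silylation of the primary alcohol; a silyl ether is chosen because, unlike an acetate, it cannot take part in the oxirane opening as a neighbouring group.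

Step 9
Reactants: 13 methyl (3R,6Z,10E)-13-[(2S,3S)-3-({[tert-butyl(dimethyl)silyl]oxy}methyl)-3-methyloxiran-2-yl]-3,11-dimethyl-7-[(trimethylsilyl)methyl]trideca-6,10-dienoate
Product: 14 methyl (3S,4R,5R,9S,10R,13R)-18-[(tert-butyldimethylsilyl)oxy]-3-hydroxylabd-8(17)-en-15-oate
Conditions: MeAlCl2 (3.0 equiv), CH2Cl2, −78 °C, 30 min; Et3N/MeOH, then aq. Rochelle salt
Reagents that add atoms: none
Why: MeAlCl2 activates the oxirane, C5 of the (E)-C5=C10 alkene opens the C4–O bond from the back (inversion at tertiary C4), the C10 cation is trapped by C9 of the allylsilane and loss of silicon from the β-silyl cation should place the alkene at C8=C17 only; the closest known reaction type is the Lewis acid-promoted, epoxide-initiated and allylsilane-terminated cation–olefin polycyclisation, including oxiranes that carry a CH2OR group on the tertiary carbon. Ring A (C4–C5) closes 6-endo with respect to both the oxirane and the alkene and ring B (C9–C10) closes 6-endo at the allylsilane alkene, both through chair-like transition states. At C4, anti opening together with the trans relation of C2 and CH2OSi on the oxirane puts CH2OSi equatorial (4α, C18) and the methyl axial; C3 keeps its (S) configuration with the oxygen equatorial; C5 and C10 follow from antiperiplanar addition across the (E)-alkene (trans fusion, axial C10 methyl); C9 follows from the allylsilane geometry (C7 and C11 trans), which places the side chain equatorial. The absolute configuration of all four new centres is relayed from the oxirane of step 7, because backside attack at C4 is possible only in the chair that holds the C3–O bond equatorial. The step needs cyclisation to outrun a 1,2-hydride shift from C18 (semipinacol opening of the epoxy silyl ether) and protodesilylation; the pre-folded 1,5-diene, the nucleophilic allylsilane, the low temperature and the proton-scavenging Lewis acid should secure this.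

Step 10
Reactants: 14 methyl (3S,4R,5R,9S,10R,13R)-18-[(tert-butyldimethylsilyl)oxy]-3-hydroxylabd-8(17)-en-15-oate
Product: 15 methyl (3S,4R,5R,9S,10R,13R)-18-[(tert-butyldimethylsilyl)oxy]-3-[(1H-imidazol-1-ylcarbonothioyl)oxy]labd-8(17)-en-15-oate
Conditions: 1,1'-thiocarbonyldiimidazole (3 equiv), DMAP (cat.), ClCH2CH2Cl, 80 °C
Reagents that add atoms: 1,1'-thiocarbonyldiimidazole, S=C(n1ccnc1)n1ccnc1
Why: Thioacylation to the imidazole-1-carbothioate (Barton–McCombie precursor) under neutral conditions, which hindered equatorial 3β-alcohols next to a quaternary C4 are known to accept on heating.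

Step 11
Reactants: 15 methyl (3S,4R,5R,9S,10R,13R)-18-[(tert-butyldimethylsilyl)oxy]-3-[(1H-imidazol-1-ylcarbonothioyl)oxy]labd-8(17)-en-15-oate
Product: 16 methyl (4R,5R,9S,10R,13R)-18-[(tert-butyldimethylsilyl)oxy]labd-8(17)-en-15-oate
Conditions: Bu3SnH (2 equiv, slow addition), AIBN (cat.), toluene, 110 °C
Reagents that add atoms: none
Why: Barton–McCombie radical deoxygenation: stannyl radical adds to C=S, β-scission gives the secondary C3 radical and Bu3SnH reduces it, while the esters, the silyl ether and the remote C8=C17 alkene (no 5- or 6-exo path from C3) should stay intact.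

Step 12
Reactants: 16 methyl (4R,5R,9S,10R,13R)-18-[(tert-butyldimethylsilyl)oxy]labd-8(17)-en-15-oate
Product: 18 methyl (4R,5R,9S,10R,13R)-18-acetoxylabd-8(17)-en-15-oate (target), via primary alcohol 17 (not isolated)
Conditions: TBAF (1.5 equiv), THF, 0 °C → rt; then Ac2O (3 equiv), Et3N, DMAP (cat.), rt
Reagents that add atoms: acetic anhydride, CC(=O)OC(C)=O
Why: Fluoride cleavage of the neopentyl silyl ether followed by acetylation of the resulting alkoxide in the same flask (one-pot desilylation–acylation), to which the methyl ester and the exocyclic alkene are inert.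

**Compound list**

1 | (5E)-6,10-dimethylundeca-5,9-dien-2-one, (E)-geranylacetone | CC(=O)CC/C=C(\C)CCC=C(C)C | starting material
2 | diethyl (5E)-6,10-dimethylundeca-1,5,9-trien-2-yl phosphate | C=C(OP(=O)(OCC)OCC)CC/C=C(\C)CCC=C(C)C | intermediate (not isolated)
3 | (5E)-6,10-dimethylundeca-5,9-dien-1-yne | C#CCC/C=C(\C)CCC=C(C)C | intermediate
4 | (2E,6E)-2,6-dimethylundeca-2,6-dien-10-yn-1-ol | C#CCC/C=C(\C)CC/C=C(\C)CO | intermediate
5 | (Z)-alkenylcopper from syn addition of Me3SiCH2Cu to the alkyne of 4, as ClMg alkoxide | [Cu]/C=C(\C[Si](C)(C)C)CC/C=C(\C)CC/C=C(\C)CO[Mg]Cl | intermediate (not isolated)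
6 | (2E,6E,10Z)-11-iodo-2,6-dimethyl-10-[(trimethylsilyl)methyl]undeca-2,6,10-trien-1-ol | I/C=C(\C[Si](C)(C)C)CC/C=C(\C)CC/C=C(\C)CO | intermediate
7 | (3R)-5-methoxy-3-methyl-5-oxopentanoic acid, methyl hydrogen (R)-3-methylglutarate | COC(=O)C[C@H](C)CC(=O)O | starting material
8 | methyl (3R)-5-hydroxy-3-methylpentanoate | COC(=O)C[C@H](C)CCO | intermediate
9 | methyl (3S)-5-iodo-3-methylpentanoate | COC(=O)C[C@H](C)CCI | intermediate
10 | [(3S)-5-methoxy-3-methyl-5-oxopentyl]zinc iodide | COC(=O)C[C@H](C)CC[Zn]I | intermediate (not isolated)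
11 | methyl (3R,6Z,10E,14E)-16-hydroxy-3,11,15-trimethyl-7-[(trimethylsilyl)methyl]hexadeca-6,10,14-trienoate | COC(=O)C[C@H](C)CC/C=C(\C[Si](C)(C)C)/CC/C=C(\C)CC/C=C(\C)CO | intermediate
12 | methyl (3R,6Z,10E)-13-[(2S,3S)-3-(hydroxymethyl)-3-methyloxiran-2-yl]-3,11-dimethyl-7-[(trimethylsilyl)methyl]trideca-6,10-dienoate | COC(=O)C[C@H](C)CC/C=C(\C[Si](C)(C)C)/CC/C=C(\C)CC[C@@H]1O[C@@]1(C)CO | intermediate
13 | methyl (3R,6Z,10E)-13-[(2S,3S)-3-({[tert-butyl(dimethyl)silyl]oxy}methyl)-3-methyloxiran-2-yl]-3,11-dimethyl-7-[(trimethylsilyl)methyl]trideca-6,10-dienoate | COC(=O)C[C@H](C)CC/C=C(\C[Si](C)(C)C)/CC/C=C(\C)CC[C@@H]1O[C@@]1(C)CO[Si](C)(C)C(C)(C)C | intermediate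
14 | methyl (3S,4R,5R,9S,10R,13R)-18-[(tert-butyldimethylsilyl)oxy]-3-hydroxylabd-8(17)-en-15-oate | C=C1CC[C@H]2[C@](C)(CO[Si](C)(C)C(C)(C)C)[C@@H](O)CC[C@]2(C)[C@H]1CC[C@@H](C)CC(=O)OC | intermediate
15 | methyl (3S,4R,5R,9S,10R,13R)-18-[(tert-butyldimethylsilyl)oxy]-3-[(1H-imidazol-1-ylcarbonothioyl)oxy]labd-8(17)-en-15-oate | C=C1CC[C@H]2[C@](C)(CO[Si](C)(C)C(C)(C)C)[C@@H](OC(=S)n3ccnc3)CC[C@]2(C)[C@H]1CC[C@@H](C)CC(=O)OC | intermediate
16 | methyl (4R,5R,9S,10R,13R)-18-[(tert-butyldimethylsilyl)oxy]labd-8(17)-en-15-oate | C=C1CC[C@H]2[C@](C)(CO[Si](C)(C)C(C)(C)C)CCC[C@]2(C)[C@H]1CC[C@@H](C)CC(=O)OC | intermediate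
17 | methyl (4R,5R,9S,10R,13R)-18-hydroxylabd-8(17)-en-15-oate | C=C1CC[C@H]2[C@](C)(CO)CCC[C@]2(C)[C@H]1CC[C@@H](C)CC(=O)OC | intermediate (not isolated)
18 | methyl (4R,5R,9S,10R,13R)-18-acetoxylabd-8(17)-en-15-oate | C=C1CC[C@H]2[C@](C)(COC(C)=O)CCC[C@]2(C)[C@H]1CC[C@@H](C)CC(=O)OC | target

**Step count**

Total: 12 steps. Longest linear sequence: 10 steps (1 → 3 → 4 → 6 → 11 → 12 → 13 → 14 → 15 → 16 → 18; steps 1, 2, 3, 6, 7, 8, 9, 10, 11, 12).

**Steps most likely to fail**

Step 9 (key step). The Lewis acid-activated epoxy silyl ether may rearrange by 1,2-hydride shift from C18 faster than the alkene attacks C4. The cascade may also stop after ring A through protodesilylation of the allylsilane. The fallback moves to a radical manifold with a silicon-free chain; it sets out from 4 and comes back at 14. Zr-catalysed methylalumination of the alkyne of 4 (Me3Al, Cp2ZrCl2, CH2Cl2) and iodinolysis would give (2E,6E,10E)-11-iodo-2,6,10-trimethylundeca-2,6,10-trien-1-ol F1. Negishi coupling with zinc reagent 10 would give methyl (3R,6E,10E,14E)-16-hydroxy-3,7,11,15-tetramethylhexadeca-6,10,14-trienoate F2. Sharpless epoxidation with L-(+)-diethyl tartrate would give methyl (3R,6E,10E)-13-[(2S,3S)-3-(hydroxymethyl)-3-methyloxiran-2-yl]-3,7,11-trimethyltrideca-6,10-dienoate F3, and silylation would give its tert-butyldimethylsilyl ether F4. Titanocene(III) chloride (Cp2TiCl2, Mn, THF, rt) would then open the oxirane homolytically at C4; the tertiary radical would cyclise 6-endo/6-endo, and the final tertiary C8 radical would be turned by a second Ti(III) into the exocyclic C8=C17 alkene, which is 14. No cation is involved, so the hydride shift cannot compete. The price is that C4 would then be set by the chair preference (CH2OSi equatorial beside the equatorial O–Ti) and no longer by inversion.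

Step 3. Addition of the α-silyl organocopper to the alkyne may be slow or incomplete, and the alkenylcopper may be protonated before iodinolysis, which would give the non-iodinated allylsilane. The fallback brings the silylmethyl carbon in as an electrophile; it sets out from 4 and comes back at 6. Copper-catalysed alkylboration of the alkyne (CuCl, Xantphos, NaOtBu, B2pin2, then ICH2SiMe3, THF; syn borylcupration with boron on the terminal carbon, then C-alkylation of the alkenylcopper with retention) would give (2E,6E,10Z)-2,6-dimethyl-11-(4,4,5,5-tetramethyl-1,3,2-dioxaborolan-2-yl)-10-[(trimethylsilyl)methyl]undeca-2,6,10-trien-1-ol F5. Ipso-iodination with retention (NaOH, I2, THF/H2O, 0 °C) would give 6.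

Step 11 (with step 10). Thioacylation of the hindered 3β-alcohol may stall. In the radical step, slow fragmentation may return alcohol 14, and the stannyl radical may add to the exocyclic alkene. The fallback is ionic; it sets out from 14 and comes back at 16. Dess–Martin oxidation would give methyl (4R,5R,9S,10R,13R)-18-[(tert-butyldimethylsilyl)oxy]-3-oxolabd-8(17)-en-15-oate F6. Condensation with tosylhydrazide (EtOH, 60 °C) would give its 3-tosylhydrazone F7. Reduction with catecholborane (CHCl3, 0 °C) followed by NaOAc·3H2O (reflux) would lose N2 and sulfinate and give the C3 methylene compound 16, without affecting the esters, the silyl ether or the alkene.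

**Further compounds**

F1 | step 9 | (2E,6E,10E)-11-iodo-2,6,10-trimethylundeca-2,6,10-trien-1-ol | I/C=C(\C)CC/C=C(\C)CC/C=C(\C)CO
F2 | step 9 | methyl (3R,6E,10E,14E)-16-hydroxy-3,7,11,15-tetramethylhexadeca-6,10,14-trienoate | COC(=O)C[C@H](C)CC/C=C(\C)CC/C=C(\C)CC/C=C(\C)CO
F3 | step 9 | methyl (3R,6E,10E)-13-[(2S,3S)-3-(hydroxymethyl)-3-methyloxiran-2-yl]-3,7,11-trimethyltrideca-6,10-dienoate | COC(=O)C[C@H](C)CC/C=C(\C)CC/C=C(\C)CC[C@@H]1O[C@@]1(C)CO
F4 | step 9 | methyl (3R,6E,10E)-13-[(2S,3S)-3-({[tert-butyl(dimethyl)silyl]oxy}methyl)-3-methyloxiran-2-yl]-3,7,11-trimethyltrideca-6,10-dienoate | COC(=O)C[C@H](C)CC/C=C(\C)CC/C=C(\C)CC[C@@H]1O[C@@]1(C)CO[Si](C)(C)C(C)(C)C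
F5 | step 3 | (2E,6E,10Z)-2,6-dimethyl-11-(4,4,5,5-tetramethyl-1,3,2-dioxaborolan-2-yl)-10-[(trimethylsilyl)methyl]undeca-2,6,10-trien-1-ol | CC1(C)OB(/C=C(\C[Si](C)(C)C)CC/C=C(\C)CC/C=C(\C)CO)OC1(C)C
F6 | step 11 | methyl (4R,5R,9S,10R,13R)-18-[(tert-butyldimethylsilyl)oxy]-3-oxolabd-8(17)-en-15-oate | C=C1CC[C@H]2[C@](C)(CO[Si](C)(C)C(C)(C)C)C(=O)CC[C@]2(C)[C@H]1CC[C@@H](C)CC(=O)OC
F7 | step 11 | methyl (4S,5R,9S,10R,13R)-18-[(tert-butyldimethylsilyl)oxy]-3-[2-(4-methylbenzenesulfonyl)hydrazinylidene]labd-8(17)-en-15-oate | C=C1CC[C@H]2[C@](C)(CO[Si](C)(C)C(C)(C)C)C(=NNS(=O)(=O)c3ccc(C)cc3)CC[C@]2(C)[C@H]1CC[C@@H](C)CC(=O)OC
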